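**Plan**

1. Feature: C2–C3–C3''–C2'' (flavanone numbering; doubly primed atoms lie in the 4-hydroxyphenyl half) is a four-carbon chain with an aryl ring (B, B'') at each end, and C4 and C4'' are lone carbonyl carbons between this chain and rings A and A''. The chain is therefore a masked 1,4-diarylbut-2-yne-1,4-diol and each carbonyl is one molecule of CO.
2. Cuts, in retrosynthetic order: the five O–benzyl bonds; O1–C2 and O1''–C2'' of rings C and C''; then C3–C4, C4–C4a, C3''–C4'' and C4''–C4a'' together; last the two alkyne–carbinol C–C bonds.
3. Forward: ethyne is joined to the two aldehydes and the diol is activated as its bis(methyl carbonate). One palladium-catalysed operation then inserts CO twice and attaches two ring-A aryl groups from a boronic acid, giving an acyclic α,α'-linked bis(chalcone).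
4. Rings C and C'' close afterwards by phenol oxa-Michael addition, once the two ortho MOM groups are removed; hydrogenolysis of the benzyl ethers ends the route.
5. Stereochemistry: C2 and C2'' (both S) come from the facial selectivity of a cinchona amine–thiourea catalyst. C3 and C3'' (both S, cis to the C2 aryl groups) come from kinetic protonation of each ring enol on the face anti to that aryl group.

Key step: step 5

Remark: the target SMILES corresponds to (2S,3S,2''S,3''S), with H2/H3 and H2''/H3'' cis in both pyranone rings; the route is built for this kinetic cis,cis isomer.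
Assumption: one of the two pseudoenantiomeric thioureas is taken to give the 2S,2''S sense of addition; which one is not assigned in advance, and the first run shows the sense.
Assumption: 3,5-bis(benzyloxy)phenol is treated as a catalogue compound (it is otherwise reached from phloroglucinol triacetate by benzylation and acetate cleavage).

**Route**

Step 1
Reactants: 1 4-methoxybenzaldehyde; 2 ethynylmagnesium bromide
Product: 3 rac-1-(4-methoxyphenyl)prop-2-yn-1-ol
Conditions: THF, 0 °C to rt; aq. NH4Cl
Reagents that add atoms: none
Why: 1,2-addition of the alkynyl Grignard reagent to the aldehyde is standard; the carbinol centre forms as a racemate, which is harmless because step 5 erases it.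

Step 2
Reactants: 3 rac-1-(4-methoxyphenyl)prop-2-yn-1-ol; 4 4-(benzyloxy)benzaldehyde
Product: 7 1-[4-(benzyloxy)phenyl]-4-(4-methoxyphenyl)but-2-yne-1,4-diyl bis(methyl carbonate), via dilithium alkynide alkoxide 5 (not isolated), via dilithium dialkoxide 6 (not isolated)
Conditions: n-BuLi (2.1 equiv), THF, −78 °C; then 4, −78 to −20 °C; then ClCO2Me (2.5 equiv), −78 to 0 °C; chromatography on Et3N-deactivated silica
Reagents that add atoms: methyl chloroformate, COC(=O)Cl
Why: two equivalents of n-BuLi give the alkoxide–acetylide dianion, whose carbon terminus adds to the second aldehyde (acetylide 1,2-addition), and both lithium alkoxides are then acylated in the same flask by the chloroformate; the second carbinol centre forms without control and both diastereomers are carried on because step 5 erases them.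

Step 3
Reactants: 8 3,5-bis(benzyloxy)phenol
Product: 9 1,3-bis(benzyloxy)-5-(methoxymethoxy)benzene
Conditions: NaH, MOMCl, DMF, 0 °C to rt
Reagents that add atoms: chloromethyl methyl ether, COCCl
Why: Williamson-type O-alkylation of the sodium phenoxide installs the acetal that later directs lithiation and is cleavable without touching the benzyl ethers.

Step 4
Reactants: 9 1,3-bis(benzyloxy)-5-(methoxymethoxy)benzene
Product: 12 [2,4-bis(benzyloxy)-6-(methoxymethoxy)phenyl]boronic acid, via aryllithium 10 (not isolated), via lithium aryltriisopropoxyborate 11 (not isolated)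
Conditions: n-BuLi (1.15 equiv), THF, 0 °C, 1 h; B(Oi-Pr)3 (1.5 equiv), −78 °C to rt; aq. NH4Cl (pH about 6)
Reagents that add atoms: triisopropyl borate, CC(C)OB(OC(C)C)OC(C)C; water, O
Why: in this directed ortho-metalation, n-BuLi bound to the MOM acetal removes the ring hydrogen flanked by OMOM and OBn (two equivalent sites) rather than the one between the two benzyloxy groups or a benzylic hydrogen, and the aryllithium is trapped by the borate ester and hydrolysed near neutrality to limit protodeboronation.

Step 5
Reactants: 7 1-[4-(benzyloxy)phenyl]-4-(4-methoxyphenyl)but-2-yne-1,4-diyl bis(methyl carbonate); 12 [2,4-bis(benzyloxy)-6-(methoxymethoxy)phenyl]boronic acid; 13 carbon monoxide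
Product: 16 (2E,3E)-2-[4-(benzyloxy)benzylidene]-1,4-bis[2,4-bis(benzyloxy)-6-(methoxymethoxy)phenyl]-3-(4-methoxybenzylidene)butane-1,4-dione, via allenyl ketone carbonate 14 (not isolated), via regioisomeric allenyl ketone carbonate 15 (not isolated)
Conditions: Pd(PPh3)4 (10 mol %), CO (5 bar), 12 (3 equiv), degassed THF, 50 °C, dark
Reagents that add atoms: none
Why: Proposed new method: zerovalent palladium should ionise one propargylic carbonate with anti SN2' attack at the distal alkyne carbon, CO then inserts into the allenyl–palladium bond, and the methoxide released with CO2 activates boronic acid 12 for transmetallation, so that reductive elimination gives allenyl ketone 14 or 15 (depending on which carbonate leaves first); the surviving carbonate is now allylic to the allene, and a second SN2' ionisation at the central allene carbon gives a buta-1,3-dien-2-ylpalladium that is carbonylated and arylated in the same way. The closest known reactions are the palladium-catalysed double alkoxycarbonylation of but-2-yne-1,4-diol derivatives to 2,3-bis(alkylidene)succinates and the carbonylative Suzuki–Miyaura ketone synthesis, which are merged here for the first time. No ring is closed and no stereocentre is created; both carbinol centres of 7 are erased, which is why its diastereomer mixture can be used. The step needs aryl transfer to the acylpalladium rather than capture by methoxide or direct allenyl–aryl coupling; this is addressed by CO pressure (insertion before transmetallation), an aprotic solvent and excess boronic acid, which binds methoxide as the borate, while the two electron-donating ortho oxygens of 12 should speed transmetallation despite the hindrance. E geometry at both arylidene groups is expected because palladium enters the allene anti to the aryl group on its terminus and because PPh3 can equilibrate the enones toward the isomer with aryl trans to aroyl.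

Step 6
Reactants: 16 (2E,3E)-2-[4-(benzyloxy)benzylidene]-1,4-bis[2,4-bis(benzyloxy)-6-(methoxymethoxy)phenyl]-3-(4-methoxybenzylidene)butane-1,4-dione
Product: 17 (2E,3E)-2-[4-(benzyloxy)benzylidene]-1,4-bis[2,4-bis(benzyloxy)-6-hydroxyphenyl]-3-(4-methoxybenzylidene)butane-1,4-dione
Conditions: HCl (conc., cat.), MeOH–THF, 40 °C, dark
Reagents that add atoms: none
Why: acid-catalysed acetal exchange with methanol cleaves both aryl MOM ethers, helped by the neighbouring carbonyl groups, while benzyl and methyl ethers are stable and the chelated 2'-hydroxy-6'-benzyloxy aryl ketones are not expected to ring-close at this acidity and temperature.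

Step 7
Reactants: 17 (2E,3E)-2-[4-(benzyloxy)benzylidene]-1,4-bis[2,4-bis(benzyloxy)-6-hydroxyphenyl]-3-(4-methoxybenzylidene)butane-1,4-dione
Product: 20 (2S,3S,2''S,3''S)-5,7,5'',7''-tetrakis(benzyloxy)-2''-[4-(benzyloxy)phenyl]-2-(4-methoxyphenyl)-3,3''-bichromane-4,4''-dione, via monoflavanone 18 (not isolated), via regioisomeric monoflavanone 19 (not isolated)
Conditions: epi-quinidine- or epi-quinine-derived 1-[3,5-bis(trifluoromethyl)phenyl]-3-(6'-methoxycinchonan-9-yl)thiourea (20 mol %, pseudoenantiomer chosen for the configuration of 20), toluene, −20 to 0 °C; AcOH quench at −20 °C, cold filtration through silica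
Reagents that add atoms: none
Why: Proposed new method: the quinuclidine nitrogen of the bifunctional catalyst deprotonates the chelated phenol while the thiourea binds the enone carbonyl, the phenoxide adds 6-endo to C2 on the catalyst-selected face (2S), and the quinuclidinium then protonates the ring enol at C3 anti to the pseudoaxial C2 aryl group (3S, cis ring), the same sequence in the other half setting C2'' and C3''; the closest known reaction is the cinchona thiourea-catalysed enantioselective oxa-Michael cyclisation of 2'-hydroxychalcones and alkylidene β-keto esters to flavanones, not yet shown on an α-branched bis(chalcone) with protonation-controlled cis selectivity.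

Step 8
Reactants: 20 (2S,3S,2''S,3''S)-5,7,5'',7''-tetrakis(benzyloxy)-2''-[4-(benzyloxy)phenyl]-2-(4-methoxyphenyl)-3,3''-bichromane-4,4''-dione
Product: 21 sikokianin A, (2S,3S,2''S,3''S)-5,7,5'',7''-tetrahydroxy-2''-(4-hydroxyphenyl)-2-(4-methoxyphenyl)-3,3''-bichromane-4,4''-dione
Conditions: H2 (1 atm), Pd/C (10 wt %), EtOAc–THF, rt
Reagents that add atoms: none
Why: heterogeneous hydrogenolysis of the five aryl benzyl ethers under neutral conditions is the usual last step for benzyl-protected flavanones and should leave the ketones, the aryl methyl ether and the four stereocentres untouched, since no base is present to enolise C3 or C3''.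

**Compound list**

1 | 4-methoxybenzaldehyde | COc1ccc(C=O)cc1 | starting material
2 | ethynylmagnesium bromide | C#C[Mg]Br | starting material
3 | rac-1-(4-methoxyphenyl)prop-2-yn-1-ol | COc1ccc(C(O)C#C)cc1 | intermediate
4 | 4-(benzyloxy)benzaldehyde | O=Cc1ccc(OCc2ccccc2)cc1 | starting material
5 | dilithium 3-(4-methoxyphenyl)-3-oxidoprop-1-yn-1-ide, formed in the flask | [Li+].[Li+].COc1ccc(C([O-])C#[C-])cc1 | intermediate
6 | dilithium 1-[4-(benzyloxy)phenyl]-4-(4-methoxyphenyl)but-2-yne-1,4-bis(olate), diastereomer mixture, formed in the flask | [Li+].[Li+].COc1ccc(C([O-])C#CC([O-])c2ccc(OCc3ccccc3)cc2)cc1 | intermediate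
7 | 1-[4-(benzyloxy)phenyl]-4-(4-methoxyphenyl)but-2-yne-1,4-diyl bis(methyl carbonate), mixture of the two racemic diastereomers | COC(=O)OC(C#CC(OC(=O)OC)c1ccc(OCc2ccccc2)cc1)c1ccc(OC)cc1 | intermediate
8 | 3,5-bis(benzyloxy)phenol | Oc1cc(OCc2ccccc2)cc(OCc2ccccc2)c1 | starting material
9 | 1,3-bis(benzyloxy)-5-(methoxymethoxy)benzene | COCOc1cc(OCc2ccccc2)cc(OCc2ccccc2)c1 | intermediate
10 | [2,4-bis(benzyloxy)-6-(methoxymethoxy)phenyl]lithium, formed in the flask | [Li]c1c(OCOC)cc(OCc2ccccc2)cc1OCc1ccccc1 | intermediate
11 | lithium [2,4-bis(benzyloxy)-6-(methoxymethoxy)phenyl]tri(propan-2-yloxy)borate, formed in the flask | [Li+].CC(C)O[B-](OC(C)C)(OC(C)C)c1c(OCOC)cc(OCc2ccccc2)cc1OCc1ccccc1 | intermediate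
12 | [2,4-bis(benzyloxy)-6-(methoxymethoxy)phenyl]boronic acid | OB(O)c1c(OCOC)cc(OCc2ccccc2)cc1OCc1ccccc1 | intermediate
13 | carbon monoxide | [C-]#[O+] | starting material
14 | 1-[4-(benzyloxy)phenyl]-2-[2,4-bis(benzyloxy)-6-(methoxymethoxy)benzoyl]-4-(4-methoxyphenyl)buta-2,3-dien-1-yl methyl carbonate, stereoisomer mixture, formed in the flask | COc1ccc(C=C=C(C(=O)c2c(OCOC)cc(OCc3ccccc3)cc2OCc2ccccc2)C(OC(=O)OC)c2ccc(OCc3ccccc3)cc2)cc1 | intermediate
15 | 4-[4-(benzyloxy)phenyl]-2-[2,4-bis(benzyloxy)-6-(methoxymethoxy)benzoyl]-1-(4-methoxyphenyl)buta-2,3-dien-1-yl methyl carbonate, stereoisomer mixture, formed in the flask | COc1ccc(C(OC(=O)OC)C(C(=O)c2c(OCOC)cc(OCc3ccccc3)cc2OCc2ccccc2)=C=Cc2ccc(OCc3ccccc3)cc2)cc1 | intermediate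
16 | (2E,3E)-2-[4-(benzyloxy)benzylidene]-1,4-bis[2,4-bis(benzyloxy)-6-(methoxymethoxy)phenyl]-3-(4-methoxybenzylidene)butane-1,4-dione | COc1ccc(/C=C(C(=O)c2c(OCOC)cc(OCc3ccccc3)cc2OCc2ccccc2)\C(C(=O)c2c(OCOC)cc(OCc3ccccc3)cc2OCc2ccccc2)=C/c2ccc(OCc3ccccc3)cc2)cc1 | intermediate
17 | (2E,3E)-2-[4-(benzyloxy)benzylidene]-1,4-bis[2,4-bis(benzyloxy)-6-hydroxyphenyl]-3-(4-methoxybenzylidene)butane-1,4-dione | COc1ccc(/C=C(C(=O)c2c(O)cc(OCc3ccccc3)cc2OCc2ccccc2)\C(C(=O)c2c(O)cc(OCc3ccccc3)cc2OCc2ccccc2)=C/c2ccc(OCc3ccccc3)cc2)cc1 | intermediate
18 | (2S,3S)-5,7-bis(benzyloxy)-3-{(1E)-3-[2,4-bis(benzyloxy)-6-hydroxyphenyl]-1-[4-(benzyloxy)phenyl]-3-oxoprop-1-en-2-yl}-2-(4-methoxyphenyl)chroman-4-one, formed in the flask | COc1ccc([C@H]2Oc3cc(OCc4ccccc4)cc(OCc4ccccc4)c3C(=O)[C@H]2\C(C(=O)c2c(O)cc(OCc3ccccc3)cc2OCc2ccccc2)=C/c2ccc(OCc3ccccc3)cc2)cc1 | intermediate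
19 | (2S,3S)-5,7-bis(benzyloxy)-2-[4-(benzyloxy)phenyl]-3-{(1E)-3-[2,4-bis(benzyloxy)-6-hydroxyphenyl]-1-(4-methoxyphenyl)-3-oxoprop-1-en-2-yl}chroman-4-one, formed in the flask | COc1ccc(/C=C(C(=O)c2c(O)cc(OCc3ccccc3)cc2OCc2ccccc2)\[C@@H]2C(=O)c3c(OCc4ccccc4)cc(OCc4ccccc4)cc3O[C@@H]2c2ccc(OCc3ccccc3)cc2)cc1 | intermediate
20 | (2S,3S,2''S,3''S)-5,7,5'',7''-tetrakis(benzyloxy)-2''-[4-(benzyloxy)phenyl]-2-(4-methoxyphenyl)-3,3''-bichromane-4,4''-dione (cis at both rings) | COc1ccc([C@H]2Oc3cc(OCc4ccccc4)cc(OCc4ccccc4)c3C(=O)[C@H]2[C@@H]2C(=O)c3c(OCc4ccccc4)cc(OCc4ccccc4)cc3O[C@@H]2c2ccc(OCc3ccccc3)cc2)cc1 | intermediate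
21 | sikokianin A, (2S,3S,2''S,3''S)-5,7,5'',7''-tetrahydroxy-2''-(4-hydroxyphenyl)-2-(4-methoxyphenyl)-3,3''-bichromane-4,4''-dione | COc1ccc([C@H]2Oc3cc(O)cc(O)c3C(=O)[C@H]2[C@@H]2C(=O)c3c(O)cc(O)cc3O[C@@H]2c2ccc(O)cc2)cc1 | target

**Step count**

Total: 8 steps. Longest linear sequence: 6 steps (steps 1, 2, 5, 6, 7, 8 from 4-methoxybenzaldehyde; the boronic acid branch, steps 3, 4, 5, 6, 7, 8, is equally long).

**Steps most likely to fail**

1. Step 5 (proposed new method). The acylpalladium intermediates may be captured by methoxide (ester formation) instead of receiving the aryl group. Direct allenyl–aryl coupling may occur without CO insertion. The hindered, electron-rich boronic acid may protodeboronate before it transmetallates. The allenyl ketone may cycloisomerise to a furan before the second ionisation, and E selectivity at the arylidene groups may be incomplete. Fallback, setting out from 7 and returning at 16: the carbonylation and the arylation are separated. The known palladium-catalysed double methoxycarbonylation of but-2-yne-1,4-diol derivatives is applied to 7 (Pd(OAc)2, PPh3, CO 10 bar, MeOH, 50 °C) and should give dimethyl (2E,3E)-2-[4-(benzyloxy)benzylidene]-3-(4-methoxybenzylidene)butanedioate F1. Aminolysis with MeNH(OMe)·HCl and i-PrMgCl in THF at −20 °C should convert it into (2E,3E)-2-[4-(benzyloxy)benzylidene]-N1,N4-dimethoxy-3-(4-methoxybenzylidene)-N1,N4-dimethylbutanediamide F2. Addition of aryllithium 10 (2.5 equiv, generated from 9 as in step 4; THF, −78 to 0 °C; Weinreb ketone synthesis) then forms the same four bonds in two stages and delivers 16.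

2. Step 7 (proposed new method). Addition to the α-branched enones may be slow. Facial selectivity at C2 or C2'' may be poor, or the second closure may be governed by the first-formed ring rather than by the catalyst. Protonation may occur syn to the aryl group, or the amine may later epimerise C3/C3'' to the more stable trans rings. The extended enol may also be protonated at the γ-carbon, moving the double bond to C3=C3''. Fallback, setting out from 17 and returning at 20: stereocontrol by catalysis is replaced by resolution. The well-known base-mediated chalcone-to-flavanone cyclisation is run with an achiral amine (Et3N, CH2Cl2, 0 °C, short contact time, AcOH quench), where protonation anti to the C2 aryl group should again favour cis rings. The cis,cis diastereomer is separated by chromatography as a racemate, that is 20 together with its mirror image ent-20 F3. Preparative HPLC on a chiral stationary phase (amylose tris(3,5-dimethylphenylcarbamate)) then provides 20.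

3. Step 8. Once the phenols are free, or on the catalyst support, C3 and C3'' may epimerise toward the trans rings. The benzylic O1–C2 and O1''–C2'' bonds may be opened reductively, or the ketones over-reduced on prolonged exposure. Fallback, setting out from 20 and returning at 21: reductive cleavage is replaced by Lewis-acid dealkylation with a cation scavenger (BCl3, pentamethylbenzene, CH2Cl2, −78 °C, then MeOH quench). This should remove the five benzyl groups without hydrogen or base, and the aryl methyl ether, which is not next to a carbonyl group, should be kept at this temperature. No new compound lies on this path.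

**Further compounds**

F1 | step 5 | dimethyl (2E,3E)-2-[4-(benzyloxy)benzylidene]-3-(4-methoxybenzylidene)butanedioate | COc1ccc(/C=C(C(=O)OC)\C(C(=O)OC)=C/c2ccc(OCc3ccccc3)cc2)cc1
F2 | step 5 | (2E,3E)-2-[4-(benzyloxy)benzylidene]-N1,N4-dimethoxy-3-(4-methoxybenzylidene)-N1,N4-dimethylbutanediamide | COc1ccc(/C=C(C(=O)N(C)OC)\C(C(=O)N(C)OC)=C/c2ccc(OCc3ccccc3)cc2)cc1
F3 | step 7 | ent-20, (2R,3R,2''R,3''R)-5,7,5'',7''-tetrakis(benzyloxy)-2''-[4-(benzyloxy)phenyl]-2-(4-methoxyphenyl)-3,3''-bichromane-4,4''-dione | COc1ccc([C@@H]2Oc3cc(OCc4ccccc4)cc(OCc4ccccc4)c3C(=O)[C@@H]2[C@H]2C(=O)c3c(OCc4ccccc4)cc(OCc4ccccc4)cc3O[C@H]2c2ccc(OCc3ccccc3)cc2)cc1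
F0 | step 8 | none | none
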